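## Retrosynthetic overview

1. The (Z)-alkylidene butenolide comes from mesylation and E1cB loss of water from a 5-(1-hydroxyalkyl)butenolide. That adduct is the key C–C bond, made by an intermolecular vinylogous Mukaiyama aldol of 2-silyloxy-3-methylfuran with the (S)-2-methyl aldehyde of the full side chain.
2. The aldehyde comes from the primary alcohol. The alcohol comes from sulfone-anion alkylation and desulfonylation, joining an allylic bromide (fragment A) to a C5 sulfone (fragment B). Fragment B is made from (R)-Roche ester, which supplies the only stereocentre.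
3. Fragment A comes from Li2CuCl4-catalysed coupling of furan-3-ylmethylmagnesium chloride with an 8-silyloxygeranyl chloride. The chloride is made from geranyl acetate by SeO2 allylic oxidation, so both E-alkenes come from geraniol.
4. No ring is built. The furan enters first with furan-3-ylmethanol and the butenolide enters last with 3-methylfuran-2(5H)-one. Only the exocyclic Z-alkene is created.

Assumption: the SMILES is read as the (5Z,2'S,6'E,10'E) isomer, and compounds 1, 7, 14, 18 and 26 are taken as catalogue chemicals.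

## Route

**Fragment A**

Step 1
Reactants: 1 geranyl acetate [(2E)-3,7-dimethylocta-2,6-dien-1-yl acetate]
Product: 2 (2E,6E)-8-hydroxy-3,7-dimethylocta-2,6-dien-1-yl acetate
Conditions: SeO2 (10 mol %), salicylic acid (10 mol %), tBuOOH (3 equiv), CH2Cl2, 0 °C → rt
Reagents that add atoms: tert-butyl hydroperoxide CC(C)(C)OO (stoichiometric oxygen source); selenium dioxide O=[Se]=O (catalytic oxygen carrier)
Why: The catalytic Riley allylic oxidation (ene reaction, then [2,3]-sigmatropic shift) attacks the electron-richer distal alkene at its E-methyl group and gives the (E)-allylic alcohol, while the acetate-deactivated 2,3-alkene is untouched and a little enal is removed by chromatography.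

Step 2
Reactants: 2 (2E,6E)-8-hydroxy-3,7-dimethylocta-2,6-dien-1-yl acetate
Product: 3 (2E,6E)-8-[(tert-butyldimethylsilyl)oxy]-3,7-dimethylocta-2,6-dien-1-yl acetate
Conditions: TBSCl, imidazole, CH2Cl2, 0 °C → rt
Reagents that add atoms: tert-butyldimethylsilyl chloride CC(C)(C)[Si](C)(C)Cl
Why: Imidazole-promoted silylation of an unhindered primary allylic alcohol is routine and differentiates the two chain ends.

Step 3
Reactants: 3 (2E,6E)-8-[(tert-butyldimethylsilyl)oxy]-3,7-dimethylocta-2,6-dien-1-yl acetate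
Product: 4 (2E,6E)-8-[(tert-butyldimethylsilyl)oxy]-3,7-dimethylocta-2,6-dien-1-ol
Conditions: K2CO3 (20 mol %), MeOH, rt
Reagents that add atoms: none
Why: Base-catalysed transesterification removes the acetate and leaves the TBS ether and both alkenes intact.

Step 4
Reactants: 4 (2E,6E)-8-[(tert-butyldimethylsilyl)oxy]-3,7-dimethylocta-2,6-dien-1-ol
Product: 6 tert-butyl{[(2E,6E)-8-chloro-2,6-dimethylocta-2,6-dien-1-yl]oxy}dimethylsilane, via allylic mesylate 5 (not isolated)
Conditions: MsCl, 2,4,6-collidine, LiCl, DMF, 0 °C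
Reagents that add atoms: methanesulfonyl chloride CS(=O)(=O)Cl (mesyl group of 5 only); lithium chloride [Li+].[Cl-] (chlorine of 6)
Why: In the Collington–Meyers chlorination the mesylate formed in the flask is displaced by chloride in an SN2 reaction under near-neutral conditions, without allylic transposition or E/Z erosion.

Step 5
Reactants: 7 furan-3-ylmethanol
Product: 9 3-(chloromethyl)furan, via furylmethyl mesylate 8 (not isolated)
Conditions: MsCl, 2,4,6-collidine, LiCl, DMF, 0 °C; pentane extraction, used at once as a dried THF solution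
Reagents that add atoms: methanesulfonyl chloride CS(=O)(=O)Cl (mesyl group of 8 only); lithium chloride [Li+].[Cl-] (chlorine of 9)
Why: The same Collington–Meyers protocol avoids free acid, which would polymerise the furan, and gives the volatile chloride cleanly.

Step 6
Reactants: 9 3-(chloromethyl)furan; 6 tert-butyl{[(2E,6E)-8-chloro-2,6-dimethylocta-2,6-dien-1-yl]oxy}dimethylsilane
Product: 11 tert-butyl{[(2E,6E)-9-(furan-3-yl)-2,6-dimethylnona-2,6-dien-1-yl]oxy}dimethylsilane, via furan-3-ylmethylmagnesium chloride 10 (not isolated)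
Conditions: 9 (1.8 equiv, slow addition), Mg turnings, THF, 0 °C → rt; then 6, Li2CuCl4 (3 mol %), THF, 0 °C
Reagents that add atoms: magnesium [Mg] (held in 10 only)
Why: The Kochi-type Li2CuCl4-catalysed Grignard cross-coupling substitutes the primary allylic chloride at its α-carbon with retention of the E-alkene, and the silyl ether is not a leaving group.

Step 7
Reactants: 11 tert-butyl{[(2E,6E)-9-(furan-3-yl)-2,6-dimethylnona-2,6-dien-1-yl]oxy}dimethylsilane
Product: 12 (2E,6E)-9-(furan-3-yl)-2,6-dimethylnona-2,6-dien-1-ol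
Conditions: Bu4NF, THF, 0 °C → rt; water work-up
Reagents that add atoms: none
Why: Fluoride-driven desilylation is specific for the Si–O bond and is harmless to the furan and the alkenes.

Step 8
Reactants: 12 (2E,6E)-9-(furan-3-yl)-2,6-dimethylnona-2,6-dien-1-ol
Product: 13 3-[(3E,7E)-9-bromo-4,8-dimethylnona-3,7-dien-1-yl]furan
Conditions: CBr4, PPh3, CH2Cl2, −20 → 0 °C; short silica plug, used the same day
Reagents that add atoms: carbon tetrabromide BrC(Br)(Br)Br
Why: The Appel reaction converts the primary allylic alcohol into the bromide under neutral conditions, so the acid-sensitive furan and the alkene geometry survive.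

**Fragment B**

Step 9
Reactants: 14 methyl (R)-3-hydroxy-2-methylpropanoate [(R)-Roche ester]
Product: 15 methyl (R)-3-[(tert-butyldiphenylsilyl)oxy]-2-methylpropanoate
Conditions: TBDPSCl, imidazole, CH2Cl2, rt
Reagents that add atoms: tert-butyldiphenylsilyl chloride CC(C)(C)[Si](Cl)(c1ccccc1)c1ccccc1
Why: This is a standard silylation, and the stereocentre of the target is taken from the chiral pool here, with the silyloxymethyl carbon becoming the later aldehyde carbon.

Step 10
Reactants: 15 methyl (R)-3-[(tert-butyldiphenylsilyl)oxy]-2-methylpropanoate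
Product: 16 (S)-3-[(tert-butyldiphenylsilyl)oxy]-2-methylpropan-1-ol
Conditions: iBu2AlH (2.5 equiv), CH2Cl2, −78 → 0 °C; aq. potassium sodium tartrate (KNaC4H4O6) work-up
Reagents that add atoms: none
Why: Hydride reduction of the ester does not touch the stereocentre, and the bulky TBDPS group does not migrate, so the pseudo-symmetric diol cannot racemise (the descriptor changes only through CIP ranking).

Step 11
Reactants: 16 (S)-3-[(tert-butyldiphenylsilyl)oxy]-2-methylpropan-1-ol
Product: 17 tert-butyl{[(R)-3-iodo-2-methylpropyl]oxy}diphenylsilane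
Conditions: PPh3, I2, imidazole (premixed), CH2Cl2, 0 °C → rt
Reagents that add atoms: iodine II
Why: The Appel-type (Garegg–Samuelsson) iodination acts at the primary carbon only, so the adjacent stereocentre is unchanged.

Step 12
Reactants: 18 methyl phenyl sulfone; 17 tert-butyl{[(R)-3-iodo-2-methylpropyl]oxy}diphenylsilane
Product: 20 tert-butyl{[(S)-2-methyl-4-(phenylsulfonyl)butyl]oxy}diphenylsilane, via phenylsulfonylmethyllithium 19 (not isolated)
Conditions: 18 (2.5 equiv), nBuLi (2.4 equiv), THF/DMPU, −78 → 0 °C; then 17, 0 °C → rt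
Reagents that add atoms: n-butyllithium [Li]CCCC (lithium of 19 only)
Why: SN2 alkylation of the sulfonyl carbanion adds one carbon to the primary iodide, and the excess anion suppresses double alkylation.

**Fragment union and endgame**

Step 13
Reactants: 20 tert-butyl{[(S)-2-methyl-4-(phenylsulfonyl)butyl]oxy}diphenylsilane; 13 3-[(3E,7E)-9-bromo-4,8-dimethylnona-3,7-dien-1-yl]furan
Product: 22 tert-butyl{[(2S,6E,10E)-13-(furan-3-yl)-2,6,10-trimethyl-4-(phenylsulfonyl)trideca-6,10-dien-1-yl]oxy}diphenylsilane (about 1:1 epimers at C4), via lithiated sulfone 21 (not isolated)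
Conditions: 20, nBuLi (1.05 equiv), THF/DMPU, −78 °C, 30 min; then 13, −78 → −20 °C
Reagents that add atoms: n-butyllithium [Li]CCCC (lithium of 21 only)
Why: Sulfone-carbanion alkylation of a primary allylic bromide is a clean SN2 process without allylic shift, and the new sulfone-bearing centre is irrelevant because it is erased in step 14.

Step 14
Reactants: 22 tert-butyl{[(2S,6E,10E)-13-(furan-3-yl)-2,6,10-trimethyl-4-(phenylsulfonyl)trideca-6,10-dien-1-yl]oxy}diphenylsilane
Product: 23 tert-butyl{[(2S,6E,10E)-13-(furan-3-yl)-2,6,10-trimethyltrideca-6,10-dien-1-yl]oxy}diphenylsilane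
Conditions: 6% Na(Hg), Na2HPO4, MeOH/THF, −20 → 0 °C
Reagents that add atoms: none
Why: Buffered single-electron reductive desulfonylation cleaves the C–S bond, and because the sulfone is homoallylic rather than allylic the alkene can neither migrate nor isomerise.

Step 15
Reactants: 23 tert-butyl{[(2S,6E,10E)-13-(furan-3-yl)-2,6,10-trimethyltrideca-6,10-dien-1-yl]oxy}diphenylsilane
Product: 24 (2S,6E,10E)-13-(furan-3-yl)-2,6,10-trimethyltrideca-6,10-dien-1-ol
Conditions: Bu4NF, THF, rt; water work-up
Reagents that add atoms: none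
Why: Fluoride desilylation frees the primary alcohol with no other reactive site in the molecule.

Step 16
Reactants: 24 (2S,6E,10E)-13-(furan-3-yl)-2,6,10-trimethyltrideca-6,10-dien-1-ol
Product: 25 (2S,6E,10E)-13-(furan-3-yl)-2,6,10-trimethyltrideca-6,10-dienal
Conditions: Dess–Martin periodinane, NaHCO3, CH2Cl2, 0 °C → rt; used without storage
Reagents that add atoms: none
Why: The buffered Dess–Martin oxidation stops at the aldehyde under essentially neutral conditions, so the α-stereocentre does not epimerise and the furan is not attacked.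

Step 17
Reactants: 26 3-methylfuran-2(5H)-one
Product: 27 tert-butyldimethyl[(3-methylfuran-2-yl)oxy]silane
Conditions: TBSOTf, Et3N, CH2Cl2, 0 °C → rt; bulb-to-bulb distillation
Reagents that add atoms: tert-butyldimethylsilyl triflate CC(C)(C)[Si](C)(C)OS(=O)(=O)C(F)(F)F
Why: Soft enolisation and O-silylation of the butenolide is driven by aromatisation to the 2-silyloxyfuran.

Step 18 (key step)
Reactants: 25 (2S,6E,10E)-13-(furan-3-yl)-2,6,10-trimethyltrideca-6,10-dienal; 27 tert-butyldimethyl[(3-methylfuran-2-yl)oxy]silane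
Product: 28 5-[(2S,6E,10E)-13-(furan-3-yl)-1-hydroxy-2,6,10-trimethyltrideca-6,10-dien-1-yl]-3-methylfuran-2(5H)-one (mixture of diastereomers at ring C5 and C1')
Conditions: 27 (1.5 equiv), BF3·OEt2 (1.1 equiv), CH2Cl2, −78 °C; sat. aq. NaHCO3 quench at −78 °C
Reagents that add atoms: none
Why: In the intermolecular vinylogous Mukaiyama aldol the highly nucleophilic silyloxyfuran attacks the activated aldehyde only through C5 and outruns any alkene or furan side reaction at −78 °C; the two new stereocentres form as a mixture that does not matter because both become sp2 in step 19, and C2' is untouched.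

Step 19
Reactants: 28 5-[(2S,6E,10E)-13-(furan-3-yl)-1-hydroxy-2,6,10-trimethyltrideca-6,10-dien-1-yl]-3-methylfuran-2(5H)-one
Product: 30 (5Z)-5-[(2S,6E,10E)-13-(furan-3-yl)-2,6,10-trimethyltrideca-6,10-dien-1-ylidene]-3-methylfuran-2(5H)-one, via secondary mesylate 29 (not isolated)
Conditions: MsCl, Et3N, CH2Cl2, −10 → 0 °C; then DBU (1.5 equiv), 0 °C, 30 min; pH 7 buffer quench
Reagents that add atoms: methanesulfonyl chloride CS(=O)(=O)Cl (mesyl group of 29 only)
Why: Mesylation followed by E1cB elimination goes through the planar 2-oxidofuran, so all diastereomers of 28 converge on the less strained Z-alkylidene butenolide, and the short cold exposure to DBU leaves the far less acidic allylic C2'–H, and hence the (S) centre, intact.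

## Compound list

1 | geranyl acetate | CC(C)=CCC/C(C)=C/COC(C)=O | starting material
2 | (2E,6E)-8-hydroxy-3,7-dimethylocta-2,6-dien-1-yl acetate | OC/C(C)=C/CC/C(C)=C/COC(C)=O | intermediate
3 | (2E,6E)-8-[(tert-butyldimethylsilyl)oxy]-3,7-dimethylocta-2,6-dien-1-yl acetate | CC(C)(C)[Si](C)(C)OC/C(C)=C/CC/C(C)=C/COC(C)=O | intermediate
4 | (2E,6E)-8-[(tert-butyldimethylsilyl)oxy]-3,7-dimethylocta-2,6-dien-1-ol | CC(C)(C)[Si](C)(C)OC/C(C)=C/CC/C(C)=C/CO | intermediate
5 | (2E,6E)-8-[(tert-butyldimethylsilyl)oxy]-3,7-dimethylocta-2,6-dien-1-yl methanesulfonate | CC(C)(C)[Si](C)(C)OC/C(C)=C/CC/C(C)=C/COS(C)(=O)=O | intermediate (not isolated)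
6 | tert-butyl{[(2E,6E)-8-chloro-2,6-dimethylocta-2,6-dien-1-yl]oxy}dimethylsilane | CC(C)(C)[Si](C)(C)OC/C(C)=C/CC/C(C)=C/CCl | intermediate
7 | furan-3-ylmethanol | OCc1ccoc1 | starting material
8 | furan-3-ylmethyl methanesulfonate | CS(=O)(=O)OCc1ccoc1 | intermediate (not isolated)
9 | 3-(chloromethyl)furan | ClCc1ccoc1 | intermediate
10 | (furan-3-ylmethyl)magnesium chloride | Cl[Mg]Cc1ccoc1 | intermediate (not isolated)
11 | tert-butyl{[(2E,6E)-9-(furan-3-yl)-2,6-dimethylnona-2,6-dien-1-yl]oxy}dimethylsilane | CC(C)(C)[Si](C)(C)OC/C(C)=C/CC/C(C)=C/CCc1ccoc1 | intermediate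
12 | (2E,6E)-9-(furan-3-yl)-2,6-dimethylnona-2,6-dien-1-ol | OC/C(C)=C/CC/C(C)=C/CCc1ccoc1 | intermediate
13 | 3-[(3E,7E)-9-bromo-4,8-dimethylnona-3,7-dien-1-yl]furan | BrC/C(C)=C/CC/C(C)=C/CCc1ccoc1 | intermediate
14 | methyl (R)-3-hydroxy-2-methylpropanoate | COC(=O)[C@H](C)CO | starting material
15 | methyl (R)-3-[(tert-butyldiphenylsilyl)oxy]-2-methylpropanoate | COC(=O)[C@H](C)CO[Si](c1ccccc1)(c1ccccc1)C(C)(C)C | intermediate
16 | (S)-3-[(tert-butyldiphenylsilyl)oxy]-2-methylpropan-1-ol | OC[C@H](C)CO[Si](c1ccccc1)(c1ccccc1)C(C)(C)C | intermediate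
17 | tert-butyl{[(R)-3-iodo-2-methylpropyl]oxy}diphenylsilane | IC[C@H](C)CO[Si](c1ccccc1)(c1ccccc1)C(C)(C)C | intermediate
18 | methyl phenyl sulfone | CS(=O)(=O)c1ccccc1 | starting material
19 | [(phenylsulfonyl)methyl]lithium | [Li]CS(=O)(=O)c1ccccc1 | intermediate (not isolated)
20 | tert-butyl{[(S)-2-methyl-4-(phenylsulfonyl)butyl]oxy}diphenylsilane | O=S(=O)(CC[C@H](C)CO[Si](c1ccccc1)(c1ccccc1)C(C)(C)C)c1ccccc1 | intermediate
21 | α-lithio derivative of 20 (lithium on the carbon bearing sulfur) | [Li]C(C[C@H](C)CO[Si](c1ccccc1)(c1ccccc1)C(C)(C)C)S(=O)(=O)c1ccccc1 | intermediate (not isolated)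
22 | tert-butyl{[(2S,6E,10E)-13-(furan-3-yl)-2,6,10-trimethyl-4-(phenylsulfonyl)trideca-6,10-dien-1-yl]oxy}diphenylsilane, C4 epimers | CC(C)(C)[Si](c1ccccc1)(c1ccccc1)OC[C@@H](C)CC(C/C(C)=C/CC/C(C)=C/CCc1ccoc1)S(=O)(=O)c1ccccc1 | intermediate
23 | tert-butyl{[(2S,6E,10E)-13-(furan-3-yl)-2,6,10-trimethyltrideca-6,10-dien-1-yl]oxy}diphenylsilane | CC(C)(C)[Si](c1ccccc1)(c1ccccc1)OC[C@@H](C)CCC/C(C)=C/CC/C(C)=C/CCc1ccoc1 | intermediate
24 | (2S,6E,10E)-13-(furan-3-yl)-2,6,10-trimethyltrideca-6,10-dien-1-ol | OC[C@@H](C)CCC/C(C)=C/CC/C(C)=C/CCc1ccoc1 | intermediate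
25 | (2S,6E,10E)-13-(furan-3-yl)-2,6,10-trimethyltrideca-6,10-dienal | O=C[C@@H](C)CCC/C(C)=C/CC/C(C)=C/CCc1ccoc1 | intermediate
26 | 3-methylfuran-2(5H)-one | CC1=CCOC1=O | starting material
27 | tert-butyldimethyl[(3-methylfuran-2-yl)oxy]silane | Cc1ccoc1O[Si](C)(C)C(C)(C)C | intermediate
28 | 5-[(2S,6E,10E)-13-(furan-3-yl)-1-hydroxy-2,6,10-trimethyltrideca-6,10-dien-1-yl]-3-methylfuran-2(5H)-one, mixture at C5 and C1' | CC1=CC(OC1=O)C(O)[C@@H](C)CCC/C(C)=C/CC/C(C)=C/CCc1ccoc1 | intermediate
29 | methanesulfonate of 28 | CC1=CC(OC1=O)C(OS(C)(=O)=O)[C@@H](C)CCC/C(C)=C/CC/C(C)=C/CCc1ccoc1 | intermediate (not isolated)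
30 | (5Z)-5-[(2S,6E,10E)-13-(furan-3-yl)-2,6,10-trimethyltrideca-6,10-dien-1-ylidene]-3-methylfuran-2(5H)-one | CC1=C/C(=C/[C@@H](C)CCC/C(C)=C/CC/C(C)=C/CCc2ccoc2)OC1=O | target

## Step count

- **Total steps:** 19.
- **Longest linear sequence:** 13 steps, namely steps 1, 2, 3, 4, 6, 7, 8, 13, 14, 15, 16, 18 and 19 (1 → 2 → 3 → 4 → 6 → 11 → 12 → 13 → 22 → 23 → 24 → 25 → 28 → 30).

## The three steps most likely to fail

**Step 6.** The risks are Wurtz dimerisation while 10 is made, and SN2' or ring-C2 attack in the coupling. The fallback reverses the polarity, so no furylmethyl organometallic is needed. It sets out from 6, uses 9 as the electrophile, and comes back at 11. Chloride 6 is displaced with PhSO2Na in DMF at rt to give the allylic phenyl sulfone F1. The anion of this sulfone (nBuLi, THF/DMPU, −78 °C) is alkylated with 9 to give the furylmethylated allylic sulfone F2. Hydride desulfonylation with LiBHEt3 and catalytic PdCl2(dppp) in THF at 0 °C then delivers 11 with the E-alkene in its original position.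

**Step 18.** The risks are Lewis acid damage to the 3-alkylfuran or the trisubstituted alkenes, and epimerisation or Prins-type loss of aldehyde 25. The fallback forms the same bond as a Wittig olefination under weakly basic conditions. It sets out from 26, uses 25, and comes back at 30, bypassing 28 and 29. Wohl–Ziegler bromination of 26 (NBS, catalytic AIBN, PhCF3, reflux) gives 5-bromo-3-methylfuran-2(5H)-one F3. Treating it with PPh3 in toluene gives (4-methyl-5-oxo-2,5-dihydrofuran-2-yl)triphenylphosphonium bromide F4. Et3N in CH2Cl2 generates the stabilised ylide in the presence of 25 and gives 30 directly. Any E-isomer is separated, or equilibrated to Z with a trace of I2 in daylight.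

**Step 19.** The risks are an insufficient Z/E ratio and base-induced erosion of the allylic (S) centre. The fallback builds the lactone ring around the alkene, so the geometry follows from an anti 5-exo-dig oxymetalation and no base stronger than Et3N is used. It sets out from 25 and comes back at 30.
- Seyferth–Gilbert homologation of 25 with dimethyl (1-diazo-2-oxopropyl)phosphonate (K2CO3, MeOH, 0 °C → rt) gives (3S,7E,11E)-14-(furan-3-yl)-3,7,11-trimethyltetradeca-7,11-dien-1-yne F5.
- Separately, prop-2-yn-1-ol is carbomagnesiated (MeMgBr, 10 mol % CuI, THF) and quenched with I2 to give (Z)-3-iodo-2-methylprop-2-en-1-ol F6.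
- F6 is oxidised with catalytic TEMPO and PhI(OAc)2 in MeCN/H2O to (Z)-3-iodo-2-methylprop-2-enoic acid F7.
- Tandem Sonogashira coupling and lactonisation of F5 with F7 (5 mol % Pd(PPh3)4, 5 mol % CuI, Et3N, MeCN, rt) gives 30.

## Further compounds

F1 | step 6 | tert-butyl{[(2E,6E)-2,6-dimethyl-8-(phenylsulfonyl)octa-2,6-dien-1-yl]oxy}dimethylsilane | CC(C)(C)[Si](C)(C)OC/C(C)=C/CC/C(C)=C/CS(=O)(=O)c1ccccc1
F2 | step 6 | tert-butyl{[(2E,6E)-9-(furan-3-yl)-2,6-dimethyl-8-(phenylsulfonyl)nona-2,6-dien-1-yl]oxy}dimethylsilane (racemic at C8) | CC(C)(C)[Si](C)(C)OC/C(C)=C/CC/C(C)=C/C(Cc1ccoc1)S(=O)(=O)c1ccccc1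
F3 | step 18 | 5-bromo-3-methylfuran-2(5H)-one (racemic) | CC1=CC(Br)OC1=O
F4 | step 18 | (4-methyl-5-oxo-2,5-dihydrofuran-2-yl)triphenylphosphonium bromide | CC1=CC(OC1=O)[P+](c1ccccc1)(c1ccccc1)c1ccccc1.[Br-]
F5 | step 19 | (3S,7E,11E)-14-(furan-3-yl)-3,7,11-trimethyltetradeca-7,11-dien-1-yne | C#C[C@@H](C)CCC/C(C)=C/CC/C(C)=C/CCc1ccoc1
F6 | step 19 | (Z)-3-iodo-2-methylprop-2-en-1-ol | OC/C(C)=C\I
F7 | step 19 | (Z)-3-iodo-2-methylprop-2-enoic acid | OC(=O)/C(C)=C\I
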